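**Retrosynthetic overview**

- The target is a linear tetramer A–CH2–B–CH2–C–CH2–D. Ring A (2-butyryl-3,5-dihydroxy-4,4-dimethylcyclohexadienone) is ring D (3-methyl-butyrylphloroglucinol) carrying one extra methyl on its methyl-bearing carbon, so removing that methyl leads back to a C2-symmetric tetramer 13.
- The strategy rests on the two inner arenes: rings B and C are the same 3-butyryl-2,4,6-trihydroxyphenyl unit, joined by the central CH2, and each carries one further CH2 (to ring A or D) on its last ring carbon. Cutting both outer CH2–ring B/ring C bonds gives methylenebis(butyrylphloroglucinol) 5 and two ortho-quinone methides 11 from Mannich base 10.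
- Dimer 5 comes from butyrylphloroglucinol 3 and formaldehyde; Mannich base 10 comes from 2,4,6-trihydroxytoluene by butyrylation and aminomethylation.
- No ring is built: rings B and C are bought as phloroglucinol, rings A and D as 2,4,6-trihydroxytoluene. Ring A is made last, by dearomatising one terminal arene.

Key step: step 5

Remark on the chemistry: ring A is drawn in the target as one enol tautomer of a 2-acylcyclohexane-1,3,5-trione. All its keto–enol tautomers are taken as the same compound. The target has no stereocentre, so no stereocontrol is needed.

**Route**

Step 1
Reactants: 1 phloroglucinol; 2 butyryl chloride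
Product: 3 butyrylphloroglucinol [1-(2,4,6-trihydroxyphenyl)butan-1-one]
Conditions: AlCl3 (4 equiv), PhNO2–CH2Cl2, 0 °C to 45 °C; then ice/1 M HCl
Reagents that add atoms: butyryl chloride 2, CCCC(=O)Cl
Why: Friedel–Crafts C-acylation of the electron-rich triol (any O-butyrate formed undergoes Fries shift under AlCl3), and the chelated aryl ketone deactivates the ring so that mono-acylation should dominate.

Step 2
Reactants: 3 butyrylphloroglucinol (3 equiv per formaldehyde); 4 formaldehyde
Product: 5 methylenebis(butyrylphloroglucinol) [two 3-butyryl-2,4,6-trihydroxyphenyl rings joined by one CH2]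
Conditions: 37% aq. HCHO (0.33 equiv per 3), KOH (1 equiv per 3), H2O, 0 °C, short contact time, Ar; then 1 M HCl; excess 3 recovered by chromatography
Reagents that add atoms: formaldehyde 4, C=O
Why: Base-mediated formaldehyde condensation of an acylphloroglucinol (Lederer–Manasse hydroxymethylation, loss of hydroxide to a quinone methide, Michael addition of a second phenoxide), with excess 3 to hold chain growth at the dimer.

Step 3
Reactants: 6 2,4,6-trihydroxytoluene; 2 butyryl chloride
Product: 7 3-methyl-butyrylphloroglucinol [1-(2,4,6-trihydroxy-3-methylphenyl)butan-1-one]
Conditions: AlCl3 (4 equiv), PhNO2–CH2Cl2, 0 °C to 45 °C; then ice/1 M HCl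
Reagents that add atoms: butyryl chloride 2, CCCC(=O)Cl
Why: Friedel–Crafts acylation in which the two free ring carbons of 6 are equivalent, so a single regioisomer is expected and the new ketone disfavours a second acylation.

Step 4
Reactants: 7 3-methyl-butyrylphloroglucinol; 4 formaldehyde; 8 dimethylamine
Product: 10 Mannich base 1-[3-(dimethylaminomethyl)-2,4,6-trihydroxy-5-methylphenyl]butan-1-one, via (dimethylamino)methanol 9 (not isolated)
Conditions: 40% aq. Me2NH (1.1 equiv) and 37% aq. HCHO (1.05 equiv) premixed in EtOH at 0 °C, then 7, 0 °C to rt; product collected as the zwitterion without heating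
Reagents that add atoms: formaldehyde 4, C=O; dimethylamine 8, CNC
Why: Phenolic Mannich reaction at the only unsubstituted ring carbon of 7, where premixing the amine and aldehyde leaves little free formaldehyde and so suppresses methylene-bridged self-dimer.

Step 5
Reactants: 5 methylenebis(butyrylphloroglucinol); 10 Mannich base (2.4 equiv)
Product: 13 C2-symmetric tetramer D–CH2–B–CH2–C–CH2–D (core 5 capped on each free ring carbon by a 3-butyryl-2,4,6-trihydroxy-5-methylbenzyl group), via ortho-quinone methide 11 (not isolated), via mono-capped trimer 12 (not isolated)
Conditions: iPr2NEt (2 equiv), degassed 1,4-dioxane, 80 °C, 10 added in portions, slow Ar sweep to carry off Me2NH; then 1 M HCl; chromatography on Sephadex LH-20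
Reagents that add atoms: none
Why: On heating, zwitterionic 10 loses dimethylamine by E1cB elimination to give ortho-quinone methide 11; the phenoxide of 5 adds to its exocyclic CH2 through the single unsubstituted carbon of ring B and tautomerises back to the arene (trimer 12), and a second round at ring C gives 13. The closest known reaction is the retro-Mannich/Michael coupling of phenolic Mannich bases with acylphloroglucinols used to make unsymmetrical methylene-bridged dimers, here run twice on one nucleophile. No ring closes and no stereocentre forms, so closure mode and stereocontrol do not arise. The step needs C- over O-alkylation and complete double capping without oligomerisation. O-adducts are benzylic aryl ethers that re-ionise to 11 whereas C-adducts rearomatise and persist, and excess 10 with removal of volatile Me2NH pushes the second capping; 10 has no free ring carbon and 5 has exactly two, so growth must stop at the tetramer. The weak amine base and moderate temperature are chosen to keep retro-Michael exchange of the existing bridges slow.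

Step 6
Reactants: 13 C2-symmetric tetramer; 14 iodomethane
Product: 15 target CNP0246352.0 (ring A = 2-butyryl-3,5-dihydroxy-4,4-dimethylcyclohexa-2,5-dienone linked through CH2 to ring B)
Conditions: NaOMe (8 equiv), MeI (0.9 equiv), MeOH, −10 °C to 0 °C, Ar; then cold 1 M HCl; 15 separated from recovered 13 and doubly methylated material on Sephadex LH-20 or reversed phase; 13 recycled
Reagents that add atoms: iodomethane 14, CI
Why: Dearomative C-methylation of a C-methyl acylphloroglucinol (the MeI/NaOMe route to acylfilicinic acids), in which MeOH favours carbon alkylation of the polyphenoxide and, among the ring carbons ortho to the most acidic para-to-acyl oxygens, only the two terminal ones carry a small methyl instead of a bulky diarylmethane CH2, so SN2 attack on MeI should occur there to give the gem-dimethyl carbon of ring A; sub-stoichiometric MeI limits methylation at both ends, and because 13 is C2-symmetric either end gives 15.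

**Compound list**

1 | phloroglucinol (benzene-1,3,5-triol) | Oc1cc(O)cc(O)c1 | starting material
2 | butyryl chloride | CCCC(=O)Cl | starting material
3 | butyrylphloroglucinol, 1-(2,4,6-trihydroxyphenyl)butan-1-one | CCCC(=O)c1c(O)cc(O)cc1O | intermediate
4 | formaldehyde (37% aqueous) | C=O | starting material
5 | methylenebis(butyrylphloroglucinol) | CCCC(=O)c1c(O)cc(O)c(Cc2c(O)cc(O)c(C(=O)CCC)c2O)c1O | intermediate
6 | 2,4,6-trihydroxytoluene (2-methylbenzene-1,3,5-triol) | Cc1c(O)cc(O)cc1O | starting material
7 | 3-methyl-butyrylphloroglucinol, 1-(2,4,6-trihydroxy-3-methylphenyl)butan-1-one | CCCC(=O)c1c(O)cc(O)c(C)c1O | intermediate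
8 | dimethylamine | CNC | starting material
9 | (dimethylamino)methanol, formed in the flask, not isolated | CN(C)CO | intermediate
10 | Mannich base, 1-[3-(dimethylaminomethyl)-2,4,6-trihydroxy-5-methylphenyl]butan-1-one | CCCC(=O)c1c(O)c(C)c(O)c(CN(C)C)c1O | intermediate
11 | ortho-quinone methide, 2-butanoyl-3,5-dihydroxy-4-methyl-6-methylidenecyclohexa-2,4-dien-1-one, not isolated | CCCC(=O)C1=C(O)C(C)=C(O)C(=C)C1=O | intermediate
12 | mono-capped trimer D–CH2–B–CH2–C with one free ring carbon on ring C, not isolated | CCCC(=O)c1c(O)c(C)c(O)c(Cc2c(O)c(Cc3c(O)cc(O)c(C(=O)CCC)c3O)c(O)c(C(=O)CCC)c2O)c1O | intermediate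
13 | C2-symmetric tetramer with two 3-methyl-butyrylphloroglucinol termini | CCCC(=O)c1c(O)c(C)c(O)c(Cc2c(O)c(Cc3c(O)c(Cc4c(O)c(C)c(O)c(C(=O)CCC)c4O)c(O)c(C(=O)CCC)c3O)c(O)c(C(=O)CCC)c2O)c1O | intermediate
14 | iodomethane | CI | starting material
15 | CNP0246352.0 | CCCC(=O)C1=C(O)C(C)(C)C(O)=C(Cc2c(O)c(Cc3c(O)c(Cc4c(O)c(C)c(O)c(C(=O)CCC)c4O)c(O)c(C(=O)CCC)c3O)c(O)c(C(=O)CCC)c2O)C1=O | target

**Summary**

Total step count: 6.
Longest linear sequence: 4 steps (steps 1, 2, 5, 6; equally steps 3, 4, 5, 6).

**Steps most likely to fail**

1. Step 6. The methylation may lack site control: attack at bridge-bearing ring carbons or on oxygen, a second methylation at the other terminus, and base-induced retro-Michael scission and reshuffling of the methylene bridges in methoxide. Fallback: install the gem-dimethyl ring before coupling, so no desymmetrisation is needed. It sets out from 7, 5 and 10 and returns at 15. Compound 7 is C-methylated (MeI, NaOMe, MeOH, 0 °C) to butyrylfilicinic acid F1, which is freed from the aromatic 3,5-dimethyl isomer by extraction into aqueous NaHCO3. F1 is aminomethylated with premixed formaldehyde and dimethylamine (reagent 9) in EtOH to give the Mannich base of butyrylfilicinic acid F2. In parallel, 5 in excess is treated with one equivalent of 10 under the conditions of step 5 and the mono-capped trimer 12 is isolated. Heating 12 with F2 in dioxane with iPr2NEt caps the last free carbon of ring C and gives 15 directly.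

2. Step 5. The second capping may stall, the quinone methide may be consumed by self-condensation, and bridges already formed may exchange under base and heat to give mixed oligomers. Fallback: form the outer bridge on a monomer and the central bridge last. It sets out from 3 and 10 and returns at 13. Compound 10 is heated with excess 3 (3 equiv) in dioxane to give the unsymmetrical dimer F3, in which only the ring derived from 3 keeps a free carbon. F3 is then condensed with half an equivalent of formaldehyde (aq. KOH, 0 °C, then HCl), which can only join two molecules through those carbons and so gives 13.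

3. Step 2. Chain growth may run past the dimer, because 5 keeps two free ring carbons and competes with 3 for formaldehyde, and bridges may exchange in alkali. Fallback: replace the in-situ hydroxymethylation by an isolated electrophile. It sets out from 3 and returns at 5. Compound 3 in excess is aminomethylated with one equivalent of premixed formaldehyde and dimethylamine (reagent 9) in EtOH at 0 °C to the mono-Mannich base F4, collected as its zwitterion. F4 is then heated with a fourfold excess of 3 in dioxane with iPr2NEt, so that the released quinone methide meets mainly monomer and gives 5; excess 3 is recovered.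

**Further compounds**

F1 | step 6 | butyrylfilicinic acid, 2-butanoyl-3,5-dihydroxy-4,4-dimethylcyclohexa-2,5-dien-1-one | CCCC(=O)C1=C(O)C(C)(C)C(O)=CC1=O
F2 | step 6 | Mannich base of butyrylfilicinic acid, 2-butanoyl-6-(dimethylaminomethyl)-3,5-dihydroxy-4,4-dimethylcyclohexa-2,5-dien-1-one | CCCC(=O)C1=C(O)C(C)(C)C(O)=C(CN(C)C)C1=O
F3 | step 5 | unsymmetrical dimer, 3-methyl-butyrylphloroglucinol–CH2–butyrylphloroglucinol | CCCC(=O)c1c(O)c(C)c(O)c(Cc2c(O)cc(O)c(C(=O)CCC)c2O)c1O
F4 | step 2 | mono-Mannich base of butyrylphloroglucinol, 1-[3-(dimethylaminomethyl)-2,4,6-trihydroxyphenyl]butan-1-one | CCCC(=O)c1c(O)cc(O)c(CN(C)C)c1O
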